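**Retrosynthetic overview**

Locants: ring A carries C1 (lactone C=O), C2 (ether O), C3 (CHO), C4 (OH), C5 (H), C6 (CH3). Ring B carries C1' (lactone O), C2' (CH2O-fumarate), C3' (OH), C4' (carboxyl carbon), C5' (lactol carbon), C6' (ether O). Ring C is the seven-membered depsidone ring and ring D the lactol.

1. The (R) lactol carbon of ring D is fixed last by crystallisation. Before that, ring D is opened to a C4' tert-butyl ester and a C5' diethyl acetal, and the fumarate is removed from the C2' CH2OH group.
2. The strategy rests on the ether oxygen on C6' of hexasubstituted ring B, which sits between four ortho substituents (C1' and C5' on ring B, C1 and C3 on ring A). C6'–C1'–C2'–C3' is read as an oxygenated diene and C4'–C5' as an alkyne, so the ether is made as a plain phenol alkylation before ring B exists.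
3. Ring B is therefore cut at C6'–C5' and C3'–C4': a Diels–Alder reaction of a 1-methoxy-1-silyloxy diene held in the enol lactone ring C with tert-butyl 4,4-diethoxybut-2-ynoate, followed by loss of methanol.
4. The diene comes from a ring A salicylic acid whose C2 oxygen carries CH2–CO–CH(CH2OBn)–CO2Me (from methyl 4-chloroacetoacetate and benzyl chloromethyl ether), by enol lactonisation and γ-silylation. Ring A comes from orsellinic acid as its allyl ester, since the ring A carboxyl must be freed beside the side-chain methyl ester.
5. Order of ring formation: ring A (bought), ring C (step 9), ring B (step 12), ring D (step 16).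

Key step: step 12

Assumption: the lactol carbon epimerises in solution by ring–chain tautomerism, so the (R) configuration is taken as defined for the crystalline solid, and alkaloid 28 is taken to be the one whose salt with the (R) epimer is the less soluble of the two diastereomeric salts.

**Route**

Step 1
Reactants: 1 orsellinic acid
Product: 2 allyl 2,4-dihydroxy-6-methylbenzoate
Conditions: allyl bromide, KHCO3, DMF, rt
Reagents that add atoms: allyl bromide, C=CCBr
Why: KHCO3 deprotonates only the carboxylic acid, so carboxylate O-alkylation should leave both phenols free, and the allyl ester can later be removed by zerovalent palladium beside the side-chain methyl ester.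

Step 2
Reactants: 2 allyl 2,4-dihydroxy-6-methylbenzoate
Product: 3 allyl 2-hydroxy-4-(methoxymethoxy)-6-methylbenzoate
Conditions: MeOCH2Cl, i-Pr2NEt, CH2Cl2, 0 °C
Reagents that add atoms: chloromethyl methyl ether, COCCl
Why: In this Williamson-type O-alkylation the C2 hydroxyl is hydrogen-bonded to the ester carbonyl, so the C4 hydroxyl should react selectively.

Step 3
Reactants: 3 allyl 2-hydroxy-4-(methoxymethoxy)-6-methylbenzoate
Product: 4 allyl 3-formyl-2-hydroxy-4-(methoxymethoxy)-6-methylbenzoate
Conditions: (CH2O)n, MgCl2, Et3N, MeCN, reflux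
Reagents that add atoms: paraformaldehyde (formaldehyde), C=O
Why: Magnesium phenoxide ortho-formylation delivers formaldehyde only ortho to the free C2 hydroxyl, and C3 is the only open ortho position, so the regiochemistry is fixed; hydride transfer to a second formaldehyde gives the aldehyde.

Step 4
Reactants: 4 allyl 3-formyl-2-hydroxy-4-(methoxymethoxy)-6-methylbenzoate
Product: 5 allyl 2-acetoxy-3-formyl-4-(methoxymethoxy)-6-methylbenzoate
Conditions: Ac2O, Et3N, DMAP (cat.), CH2Cl2, rt
Reagents that add atoms: acetic anhydride, CC(=O)OC(C)=O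
Why: DMAP-catalysed acylation masks the phenol so that the aldehyde can be acetalised without an ortho hydroxyl, and the acetate can later be removed by base without harm to the acetal.

Step 5
Reactants: 5 allyl 2-acetoxy-3-formyl-4-(methoxymethoxy)-6-methylbenzoate
Product: 6 allyl 2-acetoxy-3-(1,3-dioxolan-2-yl)-4-(methoxymethoxy)-6-methylbenzoate
Conditions: HOCH2CH2OH, HC(OEt)3, pyridinium p-toluenesulfonate (cat.), CH2Cl2, rt
Reagents that add atoms: ethylene glycol, OCCO
Why: Acid-catalysed acetalisation driven by the orthoformate as water scavenger is mild enough for the MOM ether, and the cyclic acetal is chosen because dimethyl acetals of 2,6-dioxygenated benzaldehydes hydrolyse on silica.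

Step 6
Reactants: 6 allyl 2-acetoxy-3-(1,3-dioxolan-2-yl)-4-(methoxymethoxy)-6-methylbenzoate; 7 methyl 4-chloro-3-oxobutanoate
Product: 9 allyl 3-(1,3-dioxolan-2-yl)-2-(4-methoxy-2,4-dioxobutoxy)-4-(methoxymethoxy)-6-methylbenzoate, via sodium phenoxide 8 (not isolated)
Conditions: NaOMe, MeOH/THF, 0 °C; evaporate; then 7, NaH, NaI (cat.), DMF, 0 to 50 °C
Reagents that add atoms: none
Why: Methoxide cleaves the aryl acetate much faster than the hindered allyl benzoate, and the phenoxide then displaces chloride from the chloroketone while NaH holds its acidic methylene as the enolate (Williamson ether synthesis); with the aldehyde masked no condensation onto C3 can follow.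

Step 7
Reactants: 9 allyl 3-(1,3-dioxolan-2-yl)-2-(4-methoxy-2,4-dioxobutoxy)-4-(methoxymethoxy)-6-methylbenzoate; 10 benzyl chloromethyl ether
Product: 12 allyl 2-[3-(benzyloxymethyl)-4-methoxy-2,4-dioxobutoxy]-3-(1,3-dioxolan-2-yl)-4-(methoxymethoxy)-6-methylbenzoate (racemic at C2'), via sodium enolate 11 (not isolated)
Conditions: NaH, THF, 0 °C; then 10, 0 °C to rt
Reagents that add atoms: none
Why: Alkylation of the β-keto ester enolate in THF, where the tight sodium ion pair favours carbon over oxygen, should place the CH2OBn group on C2'; the new stereocentre is racemic and disappears in step 9.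

Step 8
Reactants: 12 allyl 2-[3-(benzyloxymethyl)-4-methoxy-2,4-dioxobutoxy]-3-(1,3-dioxolan-2-yl)-4-(methoxymethoxy)-6-methylbenzoate
Product: 13 2-[3-(benzyloxymethyl)-4-methoxy-2,4-dioxobutoxy]-3-(1,3-dioxolan-2-yl)-4-(methoxymethoxy)-6-methylbenzoic acid (racemic at C2')
Conditions: Pd(PPh3)4 (cat.), PhNHMe, THF, rt; pH 5 phosphate work-up
Reagents that add atoms: none
Why: In this Tsuji–Trost deallylation zerovalent palladium ionises the allyl ester and excess N-methylaniline traps the π-allyl complex faster than the hindered β-keto ester can; methyl ester, acetal, MOM and benzyl ether are not touched.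

Step 9
Reactants: 13 2-[3-(benzyloxymethyl)-4-methoxy-2,4-dioxobutoxy]-3-(1,3-dioxolan-2-yl)-4-(methoxymethoxy)-6-methylbenzoic acid
Product: 15 methyl 3-(benzyloxy)-2-[9-(1,3-dioxolan-2-yl)-8-(methoxymethoxy)-6-methyl-5-oxo-2,3-dihydro-5H-1,4-benzodioxepin-3-ylidene]propanoate (alkene geometry of no consequence), via acid chloride 14 (not isolated)
Conditions: 1-chloro-N,N,2-trimethylprop-1-en-1-amine, CH2Cl2, 0 °C; then Et3N, CH2Cl2 (0.005 M), rt
Reagents that add atoms: none
Why: The α-chloroenamine makes the acid chloride without releasing HCl, and with an amine base the β-keto ester enolate is acylated on oxygen, which should close seven-membered ring C as the enol lactone; high dilution suppresses intermolecular acylation.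

Step 10
Reactants: 15 methyl 3-(benzyloxy)-2-[9-(1,3-dioxolan-2-yl)-8-(methoxymethoxy)-6-methyl-5-oxo-2,3-dihydro-5H-1,4-benzodioxepin-3-ylidene]propanoate
Product: 16 3-[1-(benzyloxy)-3-methoxy-3-(trimethylsilyloxy)prop-2-en-2-yl]-9-(1,3-dioxolan-2-yl)-8-(methoxymethoxy)-6-methyl-5H-1,4-benzodioxepin-5-one (mixture of ketene acetal geometries, used crude)
Conditions: Me3SiCl, LiN(SiMe3)2, THF, −78 °C; pentane, filtration under argon
Reagents that add atoms: chlorotrimethylsilane, C[Si](C)(C)Cl
Why: Vinylogous deprotonation at C6' and O-silylation of the ester is the standard way to 1-alkoxy-1-silyloxy dienes from β-oxygenated enoates; the silyl chloride is present from the start so the dienolate is trapped before it can expel the carboxylate, and the hexamethyldisilazide is too weak to metalate the C6 methyl group.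

Step 11
Reactants: 17 3,3-diethoxyprop-1-yne
Product: 19 tert-butyl 4,4-diethoxybut-2-ynoate, via lithium acetylide 18 (not isolated)
Conditions: n-BuLi, THF, −78 °C; then Boc2O, −78 to 0 °C; NH4Cl (aq)
Reagents that add atoms: di-tert-butyl dicarbonate, CC(C)(C)OC(=O)OC(=O)OC(C)(C)C
Why: Deprotonation of the terminal alkyne and acylation of the acetylide with the dicarbonate is a standard route to tert-butyl alkynoates.

Step 12
Reactants: 16 3-[1-(benzyloxy)-3-methoxy-3-(trimethylsilyloxy)prop-2-en-2-yl]-9-(1,3-dioxolan-2-yl)-8-(methoxymethoxy)-6-methyl-5H-1,4-benzodioxepin-5-one; 19 tert-butyl 4,4-diethoxybut-2-ynoate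
Product: 22 protected depsidone with free C3' phenol (C2' CH2OBn; C4' CO2t-Bu; C5' CH(OEt)2; ring A C3 dioxolane and C4 OMOM), via cycloadduct 20 (not isolated), via aryl silyl ether 21 (not isolated)
Conditions: toluene, 4 Å molecular sieves, 100 °C, sealed tube; then Et3N·3HF, THF, 0 °C
Reagents that add atoms: none
Why: The diene is a vinylogous silyl ketene acetal with its largest HOMO coefficient on C6', and the ynoate is electrophilic at C5', the carbon β to the ester, so C6'–C5' bonding should lead an asynchronous [4+2] cycloaddition that C3'–C4' bonding completes to give cyclohexa-1,4-diene 20. The closest known reaction type is the Diels–Alder reaction of 1-alkoxy-1-silyloxy-1,3-dienes with acetylenic esters, which gives salicylates after loss of alcohol; only the placement of the diene inside ring C is new as a substrate. Ring B closes as a six-membered ring in the [4+2] mode (if the process is stepwise, a vinylogous Mukaiyama–Michael addition followed by 6-exo-trig attack of the allenoate carbon C4' on the C3' oxocarbenium ion). Thermal 1,4-elimination of methanol (C6'–H and C3'–OMe) should then aromatise 20 to silyl ether 21, the silyloxy oxygen assisting ionisation of the mixed ketal, and fluoride frees the C3' phenol; the sp3 centres of 20 are lost, so no stereocentre needs control. The step needs the regiochemistry C6' to C5' and C3' to C4'. This is secured by the two oxygen donors on C3' and the acyloxy group on C1', which all polarise the diene towards C6', and by the ester being the only acceptor on the alkyne, the acetal end being none.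

Step 13
Reactants: 22 protected depsidone with free C3' phenol
Product: 23 C3' methoxymethyl ether of 22
Conditions: NaH, MeOCH2Cl, THF/DMF, 0 °C
Reagents that add atoms: chloromethyl methyl ether, COCCl
Why: Williamson-type alkylation of the sodium phenoxide caps the hydrogen-bonded C3' phenol, which prevents ortho-quinone methide formation and phenol acylation in the next two steps.

Step 14
Reactants: 23 C3' methoxymethyl ether of 22
Product: 24 depsidone with free C2' hydroxymethyl group
Conditions: H2 (1 atm), Pd/C, EtOAc, rt
Reagents that add atoms: none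
Why: Hydrogenolysis should cleave the benzyl ether on the unhindered phenyl side, because hexasubstituted ring B adsorbs poorly on palladium and in neutral EtOAc the resulting benzylic alcohol, with its ortho phenol capped, is not reduced further.

Step 15
Reactants: 24 depsidone with free C2' hydroxymethyl group; 25 (E)-4-tert-butoxy-4-oxobut-2-enoic acid
Product: 26 fully protected target (C2' CH2O–CO–CH=CH–CO2t-Bu, E)
Conditions: EDC·HCl, DMAP (cat.), CH2Cl2, 0 °C to rt
Reagents that add atoms: none
Why: Steglich esterification of the primary alcohol should carry the (E) alkene of 25 over unchanged.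

Step 16
Reactants: 26 fully protected target
Product: 27 lactol of the target as the racemate (both configurations at the lactol carbon)
Conditions: CF3CO2H/CH2Cl2/H2O, 0 °C to rt
Reagents that add atoms: water, O
Why: Aqueous acid should cleave the dioxolane, the diethyl acetal, both MOM ethers and both tert-butyl esters, and the freed C5' aldehyde and C4' acid close to the hydroxyphthalide ring D by ring–chain tautomerism, which forms the lactol carbon without selectivity.

Step 17
Reactants: 27 lactol of the target as the racemate; 28 cinchonidine or cinchonine (one alkaloid, selected to give the (R)-lactol)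
Product: 29 alkaloid salt of the (R)-lactol (fumarate carboxylate)
Conditions: 28 (1 equiv), MeCN/H2O, 50 °C, then slow cooling and ageing of the slurry at rt; filtration
Reagents that add atoms: none
Why: Proposed new method: the lactol carbon epimerises through the ring-opened 2-formylbenzoate, which the alkaloid base catalyses, while the two diastereomeric salts differ in solubility, so the less soluble one should crystallise and the liquor re-equilibrate until the solid holds one configuration, (R) with the selected alkaloid, set by the lattice of the salt; the closest known reaction type is the crystallisation-induced diastereomer transformation of epimerisable acids as alkaloid salts, and the crystallisation of single anomers of mutarotating lactols.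

Step 18
Reactants: 29 alkaloid salt of the (R)-lactol
Product: 30 target, (R)-lactol, as the crystalline solid
Conditions: 1 M HCl (aq), 0 °C, slurry; filtration, cold water wash, drying in vacuo
Reagents that add atoms: none
Why: In this solid-to-solid proton exchange the alkaloid should leave as its water-soluble hydrochloride while the water-insoluble acid stays undissolved, and in cold acid ring opening of the lactol is slow, so the (R) configuration from step 17 is kept.

**Compound list**

1 | orsellinic acid (2,4-dihydroxy-6-methylbenzoic acid) | Cc1cc(O)cc(O)c1C(=O)O | starting material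
2 | allyl 2,4-dihydroxy-6-methylbenzoate | Cc1cc(O)cc(O)c1C(=O)OCC=C | intermediate
3 | allyl 2-hydroxy-4-(methoxymethoxy)-6-methylbenzoate | Cc1cc(OCOC)cc(O)c1C(=O)OCC=C | intermediate
4 | allyl 3-formyl-2-hydroxy-4-(methoxymethoxy)-6-methylbenzoate | Cc1cc(OCOC)c(C=O)c(O)c1C(=O)OCC=C | intermediate
5 | allyl 2-acetoxy-3-formyl-4-(methoxymethoxy)-6-methylbenzoate | Cc1cc(OCOC)c(C=O)c(OC(C)=O)c1C(=O)OCC=C | intermediate
6 | allyl 2-acetoxy-3-(1,3-dioxolan-2-yl)-4-(methoxymethoxy)-6-methylbenzoate | Cc1cc(OCOC)c(C2OCCO2)c(OC(C)=O)c1C(=O)OCC=C | intermediate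
7 | methyl 4-chloro-3-oxobutanoate (methyl 4-chloroacetoacetate) | COC(=O)CC(=O)CCl | starting material
8 | sodium 2-(allyloxycarbonyl)-6-(1,3-dioxolan-2-yl)-5-(methoxymethoxy)-3-methylphenoxide | Cc1cc(OCOC)c(C2OCCO2)c([O-])c1C(=O)OCC=C.[Na+] | intermediate
9 | allyl 3-(1,3-dioxolan-2-yl)-2-(4-methoxy-2,4-dioxobutoxy)-4-(methoxymethoxy)-6-methylbenzoate | Cc1cc(OCOC)c(C2OCCO2)c(OCC(=O)CC(=O)OC)c1C(=O)OCC=C | intermediate
10 | benzyl chloromethyl ether | ClCOCc1ccccc1 | starting material
11 | sodium enolate of 9 (enolate across C1'–C2') | Cc1cc(OCOC)c(C2OCCO2)c(OCC([O-])=CC(=O)OC)c1C(=O)OCC=C.[Na+] | intermediate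
12 | allyl 2-[3-(benzyloxymethyl)-4-methoxy-2,4-dioxobutoxy]-3-(1,3-dioxolan-2-yl)-4-(methoxymethoxy)-6-methylbenzoate, racemic at C2' | Cc1cc(OCOC)c(C2OCCO2)c(OCC(=O)C(COCc2ccccc2)C(=O)OC)c1C(=O)OCC=C | intermediate
13 | 2-[3-(benzyloxymethyl)-4-methoxy-2,4-dioxobutoxy]-3-(1,3-dioxolan-2-yl)-4-(methoxymethoxy)-6-methylbenzoic acid, racemic at C2' | Cc1cc(OCOC)c(C2OCCO2)c(OCC(=O)C(COCc2ccccc2)C(=O)OC)c1C(=O)O | intermediate
14 | acid chloride of 13 | Cc1cc(OCOC)c(C2OCCO2)c(OCC(=O)C(COCc2ccccc2)C(=O)OC)c1C(=O)Cl | intermediate
15 | methyl 3-(benzyloxy)-2-[9-(1,3-dioxolan-2-yl)-8-(methoxymethoxy)-6-methyl-5-oxo-2,3-dihydro-5H-1,4-benzodioxepin-3-ylidene]propanoate, E/Z mixture | Cc1cc(OCOC)c(C3OCCO3)c2OCC(=C(COCc3ccccc3)C(=O)OC)OC(=O)c12 | intermediate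
16 | 3-[1-(benzyloxy)-3-methoxy-3-(trimethylsilyloxy)prop-2-en-2-yl]-9-(1,3-dioxolan-2-yl)-8-(methoxymethoxy)-6-methyl-5H-1,4-benzodioxepin-5-one, mixture of ketene acetal geometries | Cc1cc(OCOC)c(C3OCCO3)c2OC=C(C(COCc3ccccc3)=C(OC)O[Si](C)(C)C)OC(=O)c12 | intermediate
17 | 3,3-diethoxyprop-1-yne | C#CC(OCC)OCC | starting material
18 | lithium 3,3-diethoxyprop-1-yn-1-ide | [Li]C#CC(OCC)OCC | intermediate
19 | tert-butyl 4,4-diethoxybut-2-ynoate | CCOC(OCC)C#CC(=O)OC(C)(C)C | intermediate
20 | cycloadduct: ring B as cyclohexa-1,4-diene with C3'(OMe)(OSiMe3) and C6'(H)(OAr), mixture of diastereomers | Cc1cc(OCOC)c(C3OCCO3)c2c1C(=O)OC1=C(COCc3ccccc3)C(OC)(O[Si](C)(C)C)C(C(=O)OC(C)(C)C)=C(C(OCC)OCC)C1O2 | intermediate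
21 | C3' trimethylsilyl ether of 22 | Cc1cc(OCOC)c(C3OCCO3)c2c1C(=O)Oc1c(COCc3ccccc3)c(O[Si](C)(C)C)c(C(=O)OC(C)(C)C)c(C(OCC)OCC)c1O2 | intermediate
22 | protected depsidone: C2' CH2OBn, C3' OH, C4' CO2t-Bu, C5' CH(OEt)2; ring A C3 1,3-dioxolan-2-yl, C4 OMOM | Cc1cc(OCOC)c(C3OCCO3)c2c1C(=O)Oc1c(COCc3ccccc3)c(O)c(C(=O)OC(C)(C)C)c(C(OCC)OCC)c1O2 | intermediate
23 | C3' methoxymethyl ether of 22 | Cc1cc(OCOC)c(C3OCCO3)c2c1C(=O)Oc1c(COCc3ccccc3)c(OCOC)c(C(=O)OC(C)(C)C)c(C(OCC)OCC)c1O2 | intermediate
24 | C2' hydroxymethyl depsidone (benzyl removed from 23) | Cc1cc(OCOC)c(C3OCCO3)c2c1C(=O)Oc1c(CO)c(OCOC)c(C(=O)OC(C)(C)C)c(C(OCC)OCC)c1O2 | intermediate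
25 | (E)-4-tert-butoxy-4-oxobut-2-enoic acid (mono-tert-butyl fumarate) | CC(C)(C)OC(=O)/C=C/C(=O)O | starting material
26 | fully protected target: C2' CH2O-(E)-fumarate tert-butyl ester | Cc1cc(OCOC)c(C3OCCO3)c2c1C(=O)Oc1c(COC(=O)/C=C/C(=O)OC(C)(C)C)c(OCOC)c(C(=O)OC(C)(C)C)c(C(OCC)OCC)c1O2 | intermediate
27 | target constitution, racemic at the lactol carbon | Cc1cc(O)c(C=O)c2c1C(=O)Oc1c(COC(=O)/C=C/C(=O)O)c(O)c3c(c1O2)C(O)OC3=O | intermediate
28 | cinchonidine or cinchonine (structures 28 and 29 do not show the hand of the alkaloid) | C=CC1CN2CCC1CC2C(O)c1ccnc2ccccc12 | starting material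
29 | alkaloid salt of the (R)-lactol, fumarate carboxylate | Cc1cc(O)c(C=O)c2c1C(=O)Oc1c(COC(=O)/C=C/C(=O)[O-])c(O)c3c(c1O2)[C@H](O)OC3=O.C=CC1C[NH+]2CCC1CC2C(O)c1ccnc2ccccc12 | intermediate
30 | CNP0379578.1, (R)-lactol, (E)-fumarate half ester | Cc1cc(O)c(C=O)c2c1C(=O)Oc1c(COC(=O)/C=C/C(=O)O)c(O)c3c(c1O2)[C@H](O)OC3=O | target

**Step count**

Total: 18 steps. Longest linear sequence: 17 steps (steps 1 to 10 and 12 to 18, from orsellinic acid); the ynoate branch is one step (step 11).

**Steps most likely to fail**

Step 17. A solid solution of both diastereomeric salts may crystallise, or the salt may not crystallise at all, so the solid would not hold one configuration. The fallback uses known chemistry and sets out from 27. The racemate is resolved by preparative chromatography on an immobilised polysaccharide chiral stationary phase at low temperature with an acidified, alcohol-free eluent, where ring opening is slow. The (R) fraction is evaporated cold to the solid, and the (S) fraction is left to re-equilibrate in solution and recycled. This comes back to the route at 30 and makes no new compound (F0).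

Step 12. The hindered C6' terminus may add too slowly to the moderately activated ynoate, so the silyl ketene acetal is lost by protodesilylation or silyl migration before cycloaddition, or the Michael adduct may fail to close. The fallback sets out from 16 and uses the more electrophilic aldehyde as acceptor. Lithium acetylide 18 (from 17) is formylated with DMF and quenched into KH2PO4 buffer to give 4,4-diethoxybut-2-ynal F1. Its cycloaddition with 16 in toluene at rt to 60 °C should run with the same regiochemistry through the cycloadduct F2 and the aryl silyl ether F3 to the C4' salicylaldehyde F4 after fluoride work-up. Pinnick oxidation (NaClO2, NaH2PO4, 2-methylbut-2-ene, t-BuOH/H2O) gives the C4' acid F5. Esterification with N,N-dimethylformamide di-tert-butyl acetal in toluene at 80 °C comes back to the route at 22.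

Step 9. On the hindered trisubstituted enolate, acylation on carbon, loss of benzyl alcohol or intermolecular acylation may outrun closure of ring C. The fallback sets out from 9 and closes the lactone before the benzyloxymethyl group is introduced. Deallylation as in step 8 gives the keto acid F6. The α-chloroenamine gives the acid chloride F7, and Et3N at high dilution gives the enol lactone without the C2' substituent F8. LiN(SiMe3)2 in THF at −78 °C gives the lithium dienolate F9, which is alkylated at its α carbon C2' by 10 to give the endocyclic enol lactone with a β,γ-unsaturated ester F10. Silylation under the conditions of step 10, now by α deprotonation, gives the same diene and comes back to the route at 16.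

**Further compounds**

F0 | step 17 | none | none
F1 | step 12 | 4,4-diethoxybut-2-ynal | CCOC(OCC)C#CC=O
F2 | step 12 | cycloadduct of 16 and F1 (C4' CHO) | Cc1cc(OCOC)c(C3OCCO3)c2c1C(=O)OC1=C(COCc3ccccc3)C(OC)(O[Si](C)(C)C)C(C=O)=C(C(OCC)OCC)C1O2
F3 | step 12 | C3' trimethylsilyl ether of F4 | Cc1cc(OCOC)c(C3OCCO3)c2c1C(=O)Oc1c(COCc3ccccc3)c(O[Si](C)(C)C)c(C=O)c(C(OCC)OCC)c1O2
F4 | step 12 | protected depsidone with C3' OH and C4' CHO | Cc1cc(OCOC)c(C3OCCO3)c2c1C(=O)Oc1c(COCc3ccccc3)c(O)c(C=O)c(C(OCC)OCC)c1O2
F5 | step 12 | protected depsidone with C3' OH and C4' CO2H | Cc1cc(OCOC)c(C3OCCO3)c2c1C(=O)Oc1c(COCc3ccccc3)c(O)c(C(=O)O)c(C(OCC)OCC)c1O2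
F6 | step 9 | 3-(1,3-dioxolan-2-yl)-2-(4-methoxy-2,4-dioxobutoxy)-4-(methoxymethoxy)-6-methylbenzoic acid | Cc1cc(OCOC)c(C2OCCO2)c(OCC(=O)CC(=O)OC)c1C(=O)O
F7 | step 9 | acid chloride of F6 | Cc1cc(OCOC)c(C2OCCO2)c(OCC(=O)CC(=O)OC)c1C(=O)Cl
F8 | step 9 | methyl 2-[9-(1,3-dioxolan-2-yl)-8-(methoxymethoxy)-6-methyl-5-oxo-2,3-dihydro-5H-1,4-benzodioxepin-3-ylidene]acetate | Cc1cc(OCOC)c(C3OCCO3)c2OCC(=CC(=O)OC)OC(=O)c12
F9 | step 9 | lithium dienolate of F8 | Cc1cc(OCOC)c(C3OCCO3)c2OC=C(C=C(OC)[O-])OC(=O)c12.[Li+]
F10 | step 9 | methyl 3-(benzyloxy)-2-[9-(1,3-dioxolan-2-yl)-8-(methoxymethoxy)-6-methyl-5-oxo-5H-1,4-benzodioxepin-3-yl]propanoate, racemic | Cc1cc(OCOC)c(C3OCCO3)c2OC=C(C(COCc3ccccc3)C(=O)OC)OC(=O)c12
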